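**Strategy**

Everything rests on closing the carbocycle C1–C2–C3–C4–C5–C8 of the 6-oxabicyclo[3.2.1]octane last, by a formal (3+3) annulation of acrolein onto an intact oxolane. The step exploits that bridgeheads C1 and C5, which flank C8, are both fully substituted oxolane carbons (C5 bound to O6) and hence latent tertiary radicals. The precursor carries the complete side chain at the future C8, a carboxylic acid at the future C5 and a hydrogen oxalate at the future C1. Dual photoredox/chromium catalysis should oxidise the α-oxy carboxylate first (Giese addition to acrolein), then fragment the oxalate and deliver the second radical to the new aldehyde; all epimers at the two radical carbons converge.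

Key step: step 5

Assumption: the sense of induction in step 1 is taken from the usual chelate model for Cu(II)–bis(oxazoline)/α-keto ester complexes; the ligand antipode that gives (3R)-3 is used, and (3R)-3 is taken on as its C2 epimer pair after removal of any (3S) material.

**Route**

Step 1
Reactants: 1 auraptene; 2 methyl pyruvate
Product: 3 methyl (3R,6E)-2-hydroxy-2,6-dimethyl-8-[(2-oxo-2H-chromen-7-yl)oxy]-3-(prop-1-en-2-yl)oct-6-enoate (C2 configuration open)
Conditions: [Cu(t-Bu-box)](SbF6)2 (10 mol %), CH2Cl2, 0 °C to rt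
Reagents that add atoms: none
Why: Carbonyl-ene reaction in which the chelated α-keto ester should be attacked by the CH carbon of the distal, more electron-rich alkene (the 2,3-alkene is deactivated by the allylic aryloxy group) with transfer of a methyl hydrogen, the bis(oxazoline) ligand fixing C3 through the closed ene transition state.

Step 2
Reactants: 3
Product: 4 methyl (3S,6E)-2-hydroxy-2,6-dimethyl-3-(2-methyloxiran-2-yl)-8-[(2-oxo-2H-chromen-7-yl)oxy]oct-6-enoate (same spatial arrangement at C3 as in 3; the descriptor changes by priority only; epoxide carbon open)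
Conditions: VO(acac)2 (5 mol %), t-BuOOH, CH2Cl2, 0 °C to rt
Reagents that add atoms: tert-butyl hydroperoxide CC(C)(C)OO
Why: Hydroxyl-directed vanadium epoxidation should deliver oxygen only to the homoallylic isopropenyl group and leave the remote trisubstituted alkene and the coumarin untouched; the epoxide configuration is of no consequence.

Step 3
Reactants: 4
Product: 6 (3R)-4-hydroxy-2,4-dimethyl-3-{(3E)-3-methyl-5-[(2-oxo-2H-chromen-7-yl)oxy]pent-3-en-1-yl}oxolane-2-carboxylic acid, via oxolane methyl ester 5 (not isolated)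
Conditions: NaH, THF, 0 °C to rt; then LiOH, THF/MeOH/H2O, 50 °C; HCl to pH 3
Reagents that add atoms: lithium hydroxide [Li+].[OH-]
Why: Intramolecular Williamson-type opening of the 3,4-epoxy alcohol by the tertiary alkoxide at the CH2 terminus (5-endo; the 4-exo alternative would give a strained oxetane) should close the oxolane without touching C3, then saponification frees the acid and acidification re-closes the coumarin.

Step 4
Reactants: 6
Product: 8 (3R)-4-[(carboxycarbonyl)oxy]-2,4-dimethyl-3-{(3E)-3-methyl-5-[(2-oxo-2H-chromen-7-yl)oxy]pent-3-en-1-yl}oxolane-2-carboxylic acid, via chlorooxoacetate 7 (not isolated)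
Conditions: (COCl)2, Et2O, 0 °C to rt; then H2O
Reagents that add atoms: oxalyl chloride O=C(Cl)C(Cl)=O; water O
Why: Acylation of the hindered tertiary alcohol with excess oxalyl chloride and aqueous quench should give the tert-alkyl hydrogen oxalate, the usual radical precursor for tertiary alcohols, any acyl chloride formed at the carboxylic acid being hydrolysed back on quench.

Step 5
Reactants: 8; 9 acrolein
Product: 11 7-{[(2E)-5-[(1R,2R,5S,8R)-2-hydroxy-1,5-dimethyl-6-oxabicyclo[3.2.1]octan-8-yl]-3-methylpent-2-en-1-yl]oxy}-2H-chromen-2-one, via Giese aldehyde 10 (not isolated)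
Conditions: [Ir(dF(CF3)ppy)2(dtbbpy)]PF6 (2 mol %), CrCl2 (15 mol %), dtbbpy (15 mol %), Cs2CO3, acrolein (slight excess), DMF, 450 nm LEDs, rt; aq. NH4Cl
Reagents that add atoms: none
Why: Proposed new method: the excited Ir(III) catalyst should oxidise the more electron-rich α-alkoxy carboxylate first, the tertiary α-oxy radical at oxolane C2 adds to acrolein (Giese addition) anti to the C3 side chain and the adduct radical is reduced and protonated to aldehyde 10; the harder-to-oxidise oxalate then fragments with loss of two CO2 to the tertiary C4 radical, Cr(II) captures it, and the alkylchromium(III) adds to the tethered aldehyde in a Nozaki–Hiyama–Kishi-type 1,2-addition while Ir(II) returns Cr(III) to Cr(II). The closest known reaction types are the photoredox decarboxylative Giese addition of α-oxy acids, the photoredox fragmentation of tert-alkyl oxalates and carbonyl alkylation through alkylchromium species formed from radicals; their merger in one flask is new. The carbocycle closes 6-exo onto the aldehyde carbon and is necessarily cis-fused across oxolane C2/C4, which gives the 6-oxabicyclo[3.2.1]octane. In bicycle numbering, C5 is set by 1,2-induction from the C8 stereocentre in the Giese step, C1 by the tether (both C4 epimers of 8 converge through the planar radical), and C2 by a closed chromium alkoxide transition state that keeps the Cr–O unit on the open convex side, i.e. hydroxyl equatorial. The step needs the α-oxy radical to add to acrolein before chromium intercepts it, and the second radical to meet the internal rather than external aldehyde: the first is secured by the lower oxidation potential and high nucleophilicity of the α-oxy centre at low Cr(II) concentration, the second by the small excess of acrolein and the intramolecular 1,2-addition.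

**Compound list**

1 | auraptene, 7-{[(2E)-3,7-dimethylocta-2,6-dien-1-yl]oxy}-2H-chromen-2-one | C/C(=C\COc1ccc2ccc(=O)oc2c1)CCC=C(C)C | starting material
2 | methyl pyruvate (methyl 2-oxopropanoate) | CC(=O)C(=O)OC | starting material
3 | methyl (3R,6E)-2-hydroxy-2,6-dimethyl-8-[(2-oxo-2H-chromen-7-yl)oxy]-3-(prop-1-en-2-yl)oct-6-enoate | C/C(=C\COc1ccc2ccc(=O)oc2c1)CC[C@H](C(C)=C)C(C)(O)C(=O)OC | intermediate
4 | methyl (3S,6E)-2-hydroxy-2,6-dimethyl-3-(2-methyloxiran-2-yl)-8-[(2-oxo-2H-chromen-7-yl)oxy]oct-6-enoate | C/C(=C\COc1ccc2ccc(=O)oc2c1)CC[C@H](C1(C)CO1)C(C)(O)C(=O)OC | intermediate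
5 | methyl (3R)-4-hydroxy-2,4-dimethyl-3-{(3E)-3-methyl-5-[(2-oxo-2H-chromen-7-yl)oxy]pent-3-en-1-yl}oxolane-2-carboxylate | C/C(=C\COc1ccc2ccc(=O)oc2c1)CC[C@@H]1C(C)(O)COC1(C)C(=O)OC | intermediate (not isolated)
6 | (3R)-4-hydroxy-2,4-dimethyl-3-{(3E)-3-methyl-5-[(2-oxo-2H-chromen-7-yl)oxy]pent-3-en-1-yl}oxolane-2-carboxylic acid | C/C(=C\COc1ccc2ccc(=O)oc2c1)CC[C@@H]1C(C)(O)COC1(C)C(=O)O | intermediate
7 | (3R)-4-[(2-chloro-2-oxoacetyl)oxy]-2,4-dimethyl-3-{(3E)-3-methyl-5-[(2-oxo-2H-chromen-7-yl)oxy]pent-3-en-1-yl}oxolane-2-carboxylic acid | C/C(=C\COc1ccc2ccc(=O)oc2c1)CC[C@@H]1C(C)(OC(=O)C(Cl)=O)COC1(C)C(=O)O | intermediate (not isolated)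
8 | (3R)-4-[(carboxycarbonyl)oxy]-2,4-dimethyl-3-{(3E)-3-methyl-5-[(2-oxo-2H-chromen-7-yl)oxy]pent-3-en-1-yl}oxolane-2-carboxylic acid | C/C(=C\COc1ccc2ccc(=O)oc2c1)CC[C@@H]1C(C)(OC(=O)C(=O)O)COC1(C)C(=O)O | intermediate
9 | acrolein (prop-2-enal) | C=CC=O | starting material
10 | 2-oxo-2-({(4S,5S)-3,5-dimethyl-4-{(3E)-3-methyl-5-[(2-oxo-2H-chromen-7-yl)oxy]pent-3-en-1-yl}-5-(3-oxopropyl)oxolan-3-yl}oxy)acetic acid | C/C(=C\COc1ccc2ccc(=O)oc2c1)CC[C@@H]1C(C)(OC(=O)C(=O)O)CO[C@@]1(C)CCC=O | intermediate (not isolated)
11 | 7-{[(2E)-5-[(1R,2R,5S,8R)-2-hydroxy-1,5-dimethyl-6-oxabicyclo[3.2.1]octan-8-yl]-3-methylpent-2-en-1-yl]oxy}-2H-chromen-2-one | C/C(=C\COc1ccc2ccc(=O)oc2c1)CC[C@@H]1[C@]2(C)CO[C@@]1(C)CC[C@H]2O | target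

**Count**

Total steps: 5. Longest linear sequence: 5.

**Steps most likely to fail**

1. Step 5 (proposed new method). Chromium may intercept the first radical before conjugate addition, the oxalate may fragment out of order, the second radical or its organochromium may be protonated instead of closing the ring, and facial selectivity at the carbinol may be poor. The fallback uses known chemistry and sets out from 3. A 5-endo selenoetherification with phenylselenenyl chloride should give methyl (3S)-2,4-dimethyl-3-{(3E)-3-methyl-5-[(2-oxo-2H-chromen-7-yl)oxy]pent-3-en-1-yl}-4-(phenylselanyl)oxolane-2-carboxylate F1. Saponification with LiOH gives the corresponding acid F2. A photoredox decarboxylative Giese addition to acrolein alone, without chromium, gives the selenide aldehyde F3. Tributyltin hydride/AIBN then generates the tertiary radical from the selenide, which cyclises 6-exo onto the aldehyde, and the fallback comes back to the route at 11.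

2. Step 1. Pyruvate may react sluggishly with a trisubstituted alkene, the Lewis acid may be sequestered by the coumarin, and enantiofacial or endo/exo control at C3 may be insufficient. The fallback sets out from 1. Allylic oxidation with SeO2/t-BuOOH should give 7-{[(2E,6E)-8-hydroxy-3,7-dimethylocta-2,6-dien-1-yl]oxy}-2H-chromen-2-one F4. An Appel reaction gives the allylic bromide F5. Silver(I) oxide-mediated O-alkylation of methyl lactate gives the allyl ether F6. A [2,3]-Wittig rearrangement of its boron enolate, formed with a chiral bis-sulfonamide bromoborane and a tertiary amine, moves the ester α-carbon onto the alkene CH carbon, releases the isopropenyl group, and comes back to the route at 3.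

3. Step 3. The alkoxide may attack the tertiary epoxide carbon, the new tertiary alkoxide may lactonise onto the ester, and the epoxide may be opened by hydroxide if ring closure is incomplete. The fallback sets out from 3. A 5-endo iodoetherification with N-iodosuccinimide should give the tertiary iodide methyl (3S)-4-iodo-2,4-dimethyl-3-{(3E)-3-methyl-5-[(2-oxo-2H-chromen-7-yl)oxy]pent-3-en-1-yl}oxolane-2-carboxylate F7. Silver(I)-assisted hydrolysis (AgOTf, aqueous acetone) replaces iodide by hydroxyl, and the fallback comes back to the route at 5, which is saponified to 6 as before.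

Further compounds
F1 | step 5 | methyl (3S)-2,4-dimethyl-3-{(3E)-3-methyl-5-[(2-oxo-2H-chromen-7-yl)oxy]pent-3-en-1-yl}-4-(phenylselanyl)oxolane-2-carboxylate | C/C(=C\COc1ccc2ccc(=O)oc2c1)CC[C@@H]1C(C)([Se]c2ccccc2)COC1(C)C(=O)OC
F2 | step 5 | (3S)-2,4-dimethyl-3-{(3E)-3-methyl-5-[(2-oxo-2H-chromen-7-yl)oxy]pent-3-en-1-yl}-4-(phenylselanyl)oxolane-2-carboxylic acid | C/C(=C\COc1ccc2ccc(=O)oc2c1)CC[C@@H]1C(C)([Se]c2ccccc2)COC1(C)C(=O)O
F3 | step 5 | 3-[(2S,3S)-2,4-dimethyl-3-{(3E)-3-methyl-5-[(2-oxo-2H-chromen-7-yl)oxy]pent-3-en-1-yl}-4-(phenylselanyl)oxolan-2-yl]propanal | C/C(=C\COc1ccc2ccc(=O)oc2c1)CC[C@@H]1C(C)([Se]c2ccccc2)CO[C@@]1(C)CCC=O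
F4 | step 1 | 7-{[(2E,6E)-8-hydroxy-3,7-dimethylocta-2,6-dien-1-yl]oxy}-2H-chromen-2-one | C/C(=C\COc1ccc2ccc(=O)oc2c1)CC/C=C(\C)CO
F5 | step 1 | 7-{[(2E,6E)-8-bromo-3,7-dimethylocta-2,6-dien-1-yl]oxy}-2H-chromen-2-one | C/C(=C\COc1ccc2ccc(=O)oc2c1)CC/C=C(\C)CBr
F6 | step 1 | methyl 2-{[(2E,6E)-2,6-dimethyl-8-[(2-oxo-2H-chromen-7-yl)oxy]octa-2,6-dien-1-yl]oxy}propanoate | C/C(=C\COc1ccc2ccc(=O)oc2c1)CC/C=C(\C)COC(C)C(=O)OC
F7 | step 3 | methyl (3S)-4-iodo-2,4-dimethyl-3-{(3E)-3-methyl-5-[(2-oxo-2H-chromen-7-yl)oxy]pent-3-en-1-yl}oxolane-2-carboxylate | C/C(=C\COc1ccc2ccc(=O)oc2c1)CC[C@@H]1C(C)(I)COC1(C)C(=O)OC
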